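The target is disconnected at the E-trisubstituted alkene C13=C14 in the side chain on C9 of ring B, which carries methyl C16 on C13 and the acyloxymethyl carbon C15 on C14. One flask builds this unit from a terminal C13≡C14 alkyne by zirconium-catalysed syn methylalumination (C13–C16), formaldehyde capture of the derived aluminate (C14–C15) and O-palmitoylation. The precursor is a 15,16-dinorlabd-8(17)-en-13-yne whose axial C19 acid is masked as a 2-(trimethylsilyl)ethyl ester; it is reached from (+)-podocarpic acid, which supplies rings A and B with C4, C5 and C10 already set, by ozonolytic excision of C13 and C14 from ring C, Wittig methylenation at C8 and acetylide alkylation at C12.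

Key step: step 10

Remarks on the chemistry:
- Labdane numbering is used for every compound; for the podocarpane compounds it coincides for C1–C12 and C18–C20. In all compounds C20 and the C19 carboxyl are β (cis, both axial) and H5 is α; from step 3 on, H9 is α and the C9 chain is β (equatorial).
- The alkyne precursor keeps C14 and lacks only C15 and C16 (18 carbons in the acid part), so it is named as a 15,16-dinorlabdane, not as a trinor compound.
- Natural (+)-podocarpic acid is assumed as the commercial material; it has the same spatial arrangement at C4, C5 and C10 as the target.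

Step 1
Reactants: 1 (+)-podocarpic acid; 2 2-(trimethylsilyl)ethanol
Product: 3 2-(trimethylsilyl)ethyl 12-hydroxypodocarpa-8,11,13-trien-19-oate
Conditions: PPh3, diisopropyl azodicarboxylate (DIAD), THF, 0 °C → rt
Reagents that add atoms: none
Why: Mitsunobu esterification, in which the carboxylate (much more acidic than the phenol) attacks the primary alkoxyphosphonium carbon derived from 2, so the hindered axial C19 carbonyl is never the electrophile and no stereocentre is touched.

Step 2
Reactants: 3 2-(trimethylsilyl)ethyl 12-hydroxypodocarpa-8,11,13-trien-19-oate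
Product: 4 2-(trimethylsilyl)ethyl 8-hydroxy-13,14,15,16,17-pentanorlabd-9(11)-en-12,8-olid-19-oate (γ-hydroxybutenolide with C12(=O)–O–C8(OH) and C9=C11; ring-closed form of the (9Z)-8-oxo-9(11)-en-12-oic acid; both C8 epimers)
Conditions: O3 (about 2 equiv, followed by TLC), CH2Cl2/MeOH, −78 °C; then Me2S, −78 °C → rt
Reagents that add atoms: ozone, O=[O+][O-]
Why: Ozonolysis of the phenol ring C should cleave the electron-rich C12–C13 and C8–C14 bonds and release C13 and C14 as glyoxal, whereas C9=C11, left between the C8 ketone and the C12 carboxyl, is electron-poor and should survive, the cis keto acid then closing to the lactol.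

Step 3
Reactants: 4 2-(trimethylsilyl)ethyl 8-hydroxy-13,14,15,16,17-pentanorlabd-9(11)-en-12,8-olid-19-oate
Product: 5 8-oxo-13,14,15,16,17-pentanorlabdane-12,19-dioic acid 19-[2-(trimethylsilyl)ethyl] monoester (free C12 acid; H9 α, CH2CO2H on C9 β)
Conditions: Zn dust, AcOH, rt → 50 °C
Reagents that add atoms: none
Why: Zinc reduction of the ene-1,4-dicarbonyl system (through the ring-opened keto acid or by reductive cleavage of the γ C8–O lactone bond) gives the C8 enol, which should be protonated at C9 axially from the α face opposite the C10 methyl, so that the new C9 stereocentre carries the chain equatorial (β), which is also the thermodynamically preferred epimer next to the ketone.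

Step 4
Reactants: 5 8-oxo-13,14,15,16,17-pentanorlabdane-12,19-dioic acid 19-[2-(trimethylsilyl)ethyl] monoester
Product: 6 12-methyl 19-[2-(trimethylsilyl)ethyl] 8-oxo-13,14,15,16,17-pentanorlabdane-12,19-dioate
Conditions: MeI, K2CO3, DMF, rt
Reagents that add atoms: iodomethane, CI
Why: SN2 O-alkylation of the C12 carboxylate, under a mild base that can only move the enolisable C9 centre toward the desired equatorial epimer.

Step 5
Reactants: 6 12-methyl 19-[2-(trimethylsilyl)ethyl] 8-oxo-13,14,15,16,17-pentanorlabdane-12,19-dioate
Product: 7 12-methyl 19-[2-(trimethylsilyl)ethyl] 13,14,15,16-tetranorlabd-8(17)-ene-12,19-dioate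
Conditions: Ph3PCH3Br, KOt-Bu, THF, 0 °C → 40 °C
Reagents that add atoms: methyltriphenylphosphonium bromide, [Br-].C[P+](c1ccccc1)(c1ccccc1)c1ccccc1
Why: Wittig methylenation of the C8 ketone by the non-stabilised ylide, which reacts faster with the ketone than with either ester, and any reversible enolisation toward C9 returns the equatorial chain.

Step 6
Reactants: 7 12-methyl 19-[2-(trimethylsilyl)ethyl] 13,14,15,16-tetranorlabd-8(17)-ene-12,19-dioate
Product: 8 2-(trimethylsilyl)ethyl 12-hydroxy-13,14,15,16-tetranorlabd-8(17)-en-19-oate
Conditions: LiBH4, THF, 0 °C → rt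
Reagents that add atoms: none
Why: Chemoselective hydride reduction of the unhindered C12 methyl ester, since the C19 ester sits axially on the quaternary C4, 1,3 to the C10 methyl, and should be far slower, and LiBH4 does not attack the C8(17) alkene.

Step 7
Reactants: 8 2-(trimethylsilyl)ethyl 12-hydroxy-13,14,15,16-tetranorlabd-8(17)-en-19-oate
Product: 9 2-(trimethylsilyl)ethyl 12-iodo-13,14,15,16-tetranorlabd-8(17)-en-19-oate
Conditions: I2, PPh3, imidazole, CH2Cl2, 0 °C → rt
Reagents that add atoms: iodine, II
Why: Appel-type iodination of the primary alcohol through its alkoxyphosphonium iodide under buffered, essentially neutral conditions that spare the exocyclic alkene and the silylethyl ester.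

Step 8
Reactants: 9 2-(trimethylsilyl)ethyl 12-iodo-13,14,15,16-tetranorlabd-8(17)-en-19-oate; 10 ethynyltrimethylsilane
Product: 12 2-(trimethylsilyl)ethyl 14-(trimethylsilyl)-15,16-dinorlabd-8(17)-en-13-yn-19-oate, via lithium trimethylsilylacetylide 11 (not isolated)
Conditions: 10, n-BuLi, THF, −78 °C; then 9, DMPU, −78 °C → rt
Reagents that add atoms: none
Why: SN2 alkylation of a lithium acetylide by an unbranched primary iodide in a dipolar cosolvent, forming C12–C13, with the silyl cap preventing a second alkylation and the hindered C19 ester left alone.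

Step 9
Reactants: 12 2-(trimethylsilyl)ethyl 14-(trimethylsilyl)-15,16-dinorlabd-8(17)-en-13-yn-19-oate
Product: 13 2-(trimethylsilyl)ethyl 15,16-dinorlabd-8(17)-en-13-yn-19-oate
Conditions: K2CO3 (cat.), MeOH/THF, rt
Reagents that add atoms: none
Why: Methoxide-catalysed protodesilylation, which is selective for the silicon on the sp carbon and leaves the alkyl-bound silicon of the ester group and the hindered ester itself intact (fluoride is avoided at this stage for that reason).

Step 10
Reactants: 13 2-(trimethylsilyl)ethyl 15,16-dinorlabd-8(17)-en-13-yn-19-oate; 14 palmitoyl chloride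
Product: 18 2-(trimethylsilyl)ethyl 15-(palmitoyloxy)labda-8(17),13E-dien-19-oate, via alkenyldimethylalane 15 (not isolated), via lithium alkenylaluminate 16 (not isolated), via lithium alkoxyaluminate 17 (not isolated)
Conditions: Me3Al (3 equiv), Cp2ZrCl2 (cat.), CH2Cl2, 0 °C → rt; volatiles removed in vacuo; n-BuLi (1 equiv), THF/hexane, −78 °C; (CH2O)n, −78 °C → rt; then 14 (excess), pyridine, 4-(dimethylamino)pyridine (cat.), 0 °C → rt
Reagents that add atoms: trimethylaluminium, C[Al](C)C; formaldehyde (from paraformaldehyde), C=O
Why: Me3Al and Cp2ZrCl2 form a methylzirconocene–aluminium pair that adds methyl and metal syn across the terminal alkyne, methyl to the internal carbon C13 and metal to C14, and transmetalation gives the (E)-alkenylalane 15 (C13–C16 formed). n-BuLi converts 15 into the aluminate 16, whose C14–Al bond adds to monomeric formaldehyde with retention of alkene geometry (C14–C15 formed), and the aluminium-bound alkoxide 17 is O-acylated by 14 under 4-(dimethylamino)pyridine catalysis. The closest known reaction type is the zirconium-catalysed methylalumination of terminal alkynes with formaldehyde trapping of the aluminate (Negishi carboalumination), joined to the familiar in situ acylation of aluminium alkoxides. No ring is closed and no stereocentre is created; the element formed is the E geometry of C13=C14, fixed by the syn addition before C15 is attached. The step needs regioselectivity (methyl to C13) and syn stereospecificity, both secured by the unhindered terminal alkyne, which C11 and C12 insulate from the decalin. The 1,1-disubstituted C8(17) alkene is inert to methylalumination under these conditions, and the axial C19 ester, shielded by C20 and ring A, should resist Me3Al and the single equivalent of n-BuLi, which aluminium consumes first.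

Step 11
Reactants: 18 2-(trimethylsilyl)ethyl 15-(palmitoyloxy)labda-8(17),13E-dien-19-oate
Product: 19 15-(palmitoyloxy)labda-8(17),13E-dien-19-oic acid (target)
Conditions: TBAF, THF, 0 °C → rt; then cold dilute aq. HCl work-up
Reagents that add atoms: none
Why: Fluoride attacks silicon and triggers β-elimination to ethylene, Me3SiF and the C19 carboxylate, so the hindered carbonyl is never attacked and the primary allylic palmitate, both alkenes and all stereocentres should be left as they are.

Compound list
1 | (+)-podocarpic acid (12-hydroxypodocarpa-8,11,13-trien-19-oic acid) | Oc1ccc2CC[C@@H]3[C@](C)(CCC[C@]3(C)C(=O)O)c2c1 | starting material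
2 | 2-(trimethylsilyl)ethanol | OCC[Si](C)(C)C | starting material
3 | 2-(trimethylsilyl)ethyl 12-hydroxypodocarpa-8,11,13-trien-19-oate | Oc1ccc2CC[C@@H]3[C@](C)(CCC[C@]3(C)C(=O)OCC[Si](C)(C)C)c2c1 | intermediate
4 | 2-(trimethylsilyl)ethyl 8-hydroxy-13,14,15,16,17-pentanorlabd-9(11)-en-12,8-olid-19-oate (lactol, C8 epimers) | O=C1OC2(O)CC[C@@H]3[C@](C)(CCC[C@]3(C)C(=O)OCC[Si](C)(C)C)C2=C1 | intermediate
5 | 8-oxo-13,14,15,16,17-pentanorlabdane-12,19-dioic acid 19-[2-(trimethylsilyl)ethyl] monoester (H9 α) | O=C1CC[C@@H]2[C@](C)(CCC[C@]2(C)C(=O)OCC[Si](C)(C)C)[C@H]1CC(=O)O | intermediate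
6 | 12-methyl 19-[2-(trimethylsilyl)ethyl] 8-oxo-13,14,15,16,17-pentanorlabdane-12,19-dioate | O=C1CC[C@@H]2[C@](C)(CCC[C@]2(C)C(=O)OCC[Si](C)(C)C)[C@H]1CC(=O)OC | intermediate
7 | 12-methyl 19-[2-(trimethylsilyl)ethyl] 13,14,15,16-tetranorlabd-8(17)-ene-12,19-dioate | C=C1CC[C@@H]2[C@](C)(CCC[C@]2(C)C(=O)OCC[Si](C)(C)C)[C@H]1CC(=O)OC | intermediate
8 | 2-(trimethylsilyl)ethyl 12-hydroxy-13,14,15,16-tetranorlabd-8(17)-en-19-oate | C=C1CC[C@@H]2[C@](C)(CCC[C@]2(C)C(=O)OCC[Si](C)(C)C)[C@H]1CCO | intermediate
9 | 2-(trimethylsilyl)ethyl 12-iodo-13,14,15,16-tetranorlabd-8(17)-en-19-oate | C=C1CC[C@@H]2[C@](C)(CCC[C@]2(C)C(=O)OCC[Si](C)(C)C)[C@H]1CCI | intermediate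
10 | ethynyltrimethylsilane | C#C[Si](C)(C)C | starting material
11 | lithium trimethylsilylacetylide (not isolated) | [Li]C#C[Si](C)(C)C | intermediate
12 | 2-(trimethylsilyl)ethyl 14-(trimethylsilyl)-15,16-dinorlabd-8(17)-en-13-yn-19-oate | C=C1CC[C@@H]2[C@](C)(CCC[C@]2(C)C(=O)OCC[Si](C)(C)C)[C@H]1CCC#C[Si](C)(C)C | intermediate
13 | 2-(trimethylsilyl)ethyl 15,16-dinorlabd-8(17)-en-13-yn-19-oate (key-step precursor) | C=C1CC[C@@H]2[C@](C)(CCC[C@]2(C)C(=O)OCC[Si](C)(C)C)[C@H]1CCC#C | intermediate
14 | palmitoyl chloride (hexadecanoyl chloride) | CCCCCCCCCCCCCCCC(=O)Cl | starting material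
15 | 2-(trimethylsilyl)ethyl 14-(dimethylalumanyl)-15-norlabda-8(17),13E-dien-19-oate (not isolated) | C=C1CC[C@@H]2[C@](C)(CCC[C@]2(C)C(=O)OCC[Si](C)(C)C)[C@H]1CC/C(C)=C/[Al](C)C | intermediate
16 | lithium butyl(dimethyl)aluminate of 15, aluminium on C14 (not isolated) | C=C1CC[C@@H]2[C@](C)(CCC[C@]2(C)C(=O)OCC[Si](C)(C)C)[C@H]1CC/C(C)=C/[Al-](C)(C)CCCC.[Li+] | intermediate
17 | lithium butyl(dimethyl)aluminate of the C15 alkoxide of the (13E)-allylic alcohol (not isolated) | C=C1CC[C@@H]2[C@](C)(CCC[C@]2(C)C(=O)OCC[Si](C)(C)C)[C@H]1CC/C(C)=C/CO[Al-](C)(C)CCCC.[Li+] | intermediate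
18 | 2-(trimethylsilyl)ethyl 15-(palmitoyloxy)labda-8(17),13E-dien-19-oate (key-step product) | C=C1CC[C@@H]2[C@](C)(CCC[C@]2(C)C(=O)OCC[Si](C)(C)C)[C@H]1CC/C(C)=C/COC(=O)CCCCCCCCCCCCCCC | intermediate
19 | 15-(palmitoyloxy)labda-8(17),13E-dien-19-oic acid, (4S,5R,9S,10R) | C=C1CC[C@@H]2[C@](C)(CCC[C@]2(C)C(=O)O)[C@H]1CC/C(C)=C/COC(=O)CCCCCCCCCCCCCCC | target

Total step count: 11
Longest linear sequence: 11 steps (1 → 19)

Steps most likely to fail

Step 10. The one-flask acylation may stall because methyl or butyl groups are transferred from aluminium to the acid chloride, or because the aluminium-bound alkoxide is acylated incompletely. The fallback sets out from 13: the methylalumination, aluminate formation and formaldehyde addition are run as in step 10 but quenched with aqueous NH4Cl instead of the acid chloride. This should give the free allylic alcohol, 2-(trimethylsilyl)ethyl 15-hydroxylabda-8(17),13E-dien-19-oate F1. In a separate flask F1 is esterified with 14, pyridine and catalytic 4-(dimethylamino)pyridine in CH2Cl2 at 0 °C, which comes back to the route at 18.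

Step 2. Ozone may over-oxidise by also cleaving C9=C11, or open the phenol ring unselectively. The fallback sets out from 3 and separates dearomatisation from cleavage. Oxidation with PhI(OAc)2 in MeCN/H2O at 0 °C should add water at C8, para to the phenol oxygen, and give the para-quinol, 2-(trimethylsilyl)ethyl 8-hydroxy-12-oxopodocarpa-9(11),13-dien-19-oate F2. Lemieux–Johnson oxidation with OsO4 (cat.) and excess NaIO4 (2,6-lutidine, dioxane/H2O) should dihydroxylate the less substituted C13=C14 enone bond. Periodate then cleaves C8–C14, C13–C14 and the C12–C13 ketol bond, with C13 and C14 leaving as formic acid. This comes back to the route at 4.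

Step 11. The allylic palmitate may be lost through ester cleavage by basic fluoride or adventitious hydroxide while the silylethyl group is removed. The fallback sets out from 13 and changes the order so that the labile ester never meets fluoride. The alcohol, 2-(trimethylsilyl)ethyl 15-hydroxylabda-8(17),13E-dien-19-oate F1, is made as described for the fallback to step 10. TBAF in THF then frees the acid to give 15-hydroxylabda-8(17),13E-dien-19-oic acid (isocupressic acid) F3. The primary allylic hydroxyl of F3 is acylated selectively with 14 and pyridine in CH2Cl2 at 0 °C, and any mixed anhydride formed at the hindered C19 carboxyl is hydrolysed during aqueous NaHCO3 work-up. This comes back to the route at 19.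

Further compounds
F1 | step 10 | 2-(trimethylsilyl)ethyl 15-hydroxylabda-8(17),13E-dien-19-oate | C=C1CC[C@@H]2[C@](C)(CCC[C@]2(C)C(=O)OCC[Si](C)(C)C)[C@H]1CC/C(C)=C/CO
F2 | step 2 | 2-(trimethylsilyl)ethyl 8-hydroxy-12-oxopodocarpa-9(11),13-dien-19-oate (para-quinol, C8 epimers) | O=C1C=CC2(O)CC[C@@H]3[C@](C)(CCC[C@]3(C)C(=O)OCC[Si](C)(C)C)C2=C1
F3 | step 11 | 15-hydroxylabda-8(17),13E-dien-19-oic acid (isocupressic acid) | C=C1CC[C@@H]2[C@](C)(CCC[C@]2(C)C(=O)O)[C@H]1CC/C(C)=C/CO
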